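**Plan**
Numbering: 2H-chromene numbering (O1, C2, C3, C4, C4a, C5–C8, C8a). Ring A is the benzo ring, ring B the resorcinol ring, ring C the pyran ring.
Cuts: the two MOM ethers; O1–C8a (ring C); C2–C3 (CH2OH); C3–C1' (ring B); C3=C4 (back to an aldehyde on C4a); C4a–CHO; C6–prenyl.
Enabling feature: in ring A, C8 bears hydrogen and lies between C7–OMe and C8a–O1, and O1 is meta to both methoxy groups. A chlorine parked on C8 makes a 2-chloroanisole unit that can lose HCl across C8/C8a to one aryne only. C7–OMe and the (Z)-CH2O− arm on C4a both direct attack to C8a, and the chlorine disappears in the same event.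
Forward: 4-chlororesorcinol dimethyl ether takes prenyl between its methoxy groups, then CHO (ring A complete). CHO becomes CH=CBr2, ring B is joined, then CH2OH, ring C closes last, and MOM removal ends the route.
Stereochemistry: there is no stereocentre. The C3=C4 geometry (CH2O cis to ring A) comes from the trans-selective Suzuki coupling of the dibromoalkene and from retention in the Stille coupling.

Key step: step 8

**Step 1**
Reactants: 1 1-chloro-2,4-dimethoxybenzene; 2 prenyl bromide (1-bromo-3-methylbut-2-ene)
Product: 4 1-chloro-2,4-dimethoxy-3-(3-methylbut-2-en-1-yl)benzene, via aryllithium 3 (not isolated)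
Conditions: n-BuLi, THF, 0 °C; then 2, −78 °C → rt
Reagents that add atoms: none
Why: Directed ortho-metalation, in which the two methoxy groups cooperate to place lithium on the carbon between them (chlorine does not exchange with n-BuLi here and is meta to the carbanion, so no aryne can form), followed by SN2 alkylation of aryllithium 3 with the primary allylic bromide.

**Step 2**
Reactants: 4 1-chloro-2,4-dimethoxy-3-(3-methylbut-2-en-1-yl)benzene
Product: 6 5-chloro-2,4-dimethoxy-3-(3-methylbut-2-en-1-yl)benzaldehyde, via iminium salt 5 (not isolated)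
Conditions: POCl3, DMF, 0 → 70 °C; then aq NaOAc
Reagents that add atoms: N,N-dimethylformamide CN(C)C=O; water O
Why: Vilsmeier–Haack formylation, in which only one of the two free ring positions is ortho and para to the methoxy groups, the chloroiminium ion is too weak an electrophile for the isolated trisubstituted alkene, and buffered hydrolysis of 5 keeps acid away from the prenyl group.

**Step 3**
Reactants: 6 5-chloro-2,4-dimethoxy-3-(3-methylbut-2-en-1-yl)benzaldehyde
Product: 7 1-chloro-5-(2,2-dibromoethenyl)-2,4-dimethoxy-3-(3-methylbut-2-en-1-yl)benzene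
Conditions: CBr4, PPh3, CH2Cl2, 0 °C
Reagents that add atoms: carbon tetrabromide BrC(Br)(Br)Br
Why: Ramirez dibromo-olefination (first stage of the Corey–Fuchs sequence), a Wittig reaction of Ph3P=CBr2 with the aldehyde under neutral conditions that should leave the prenyl group, the aryl chloride and the ethers untouched.

**Step 4**
Reactants: 8 4-bromoresorcinol
Product: 9 1-bromo-2,4-bis(methoxymethoxy)benzene
Conditions: MOMCl, i-Pr2NEt, CH2Cl2, 0 °C → rt
Reagents that add atoms: chloromethyl methyl ether COCCl
Why: Williamson-type O-alkylation of both phenols to methoxymethyl acetals, which withstand the organolithium, palladium and lithium amide steps ahead.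

**Step 5**
Reactants: 9 1-bromo-2,4-bis(methoxymethoxy)benzene
Product: 11 [2,4-bis(methoxymethoxy)phenyl]boronic acid, via ring B aryllithium 10 (not isolated)
Conditions: n-BuLi, THF, −78 °C; B(OiPr)3, −78 °C → rt; aq NH4Cl
Reagents that add atoms: triisopropyl borate CC(C)OB(OC(C)C)OC(C)C; water O
Why: Bromine–lithium exchange at −78 °C is faster than MOM-directed ring metalation, and borylation of 10 with near-neutral hydrolysis should give the boronic acid without loss of the acetals.

**Step 6**
Reactants: 7 1-chloro-5-(2,2-dibromoethenyl)-2,4-dimethoxy-3-(3-methylbut-2-en-1-yl)benzene; 11 [2,4-bis(methoxymethoxy)phenyl]boronic acid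
Product: 12 (Z)-1-[2,4-bis(methoxymethoxy)phenyl]-1-bromo-2-[5-chloro-2,4-dimethoxy-3-(3-methylbut-2-en-1-yl)phenyl]ethene (rings A and B trans, Br cis to ring A)
Conditions: Pd2(dba)3, P(2-furyl)3, aq Na2CO3, 1,4-dioxane, 65 °C
Reagents that add atoms: none
Why: Stereoselective Suzuki–Miyaura mono-coupling of a 1,1-dibromoalkene, in which zerovalent palladium inserts faster into the less hindered C–Br bond trans to ring A, so ring B enters trans to ring A with retention while the second bromine and the electron-rich aryl chloride stay.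

**Step 7**
Reactants: 12 the (Z)-bromoalkene
Product: 13 (Z)-2-[2,4-bis(methoxymethoxy)phenyl]-3-[5-chloro-2,4-dimethoxy-3-(3-methylbut-2-en-1-yl)phenyl]prop-2-en-1-ol (CH2OH cis to ring A)
Conditions: Bu3SnCH2OH, Pd(PPh3)4, 1,4-dioxane, 100 °C
Reagents that add atoms: (tributylstannyl)methanol CCCC[Sn](CO)(CCCC)CCCC
Why: Migita–Kosugi–Stille hydroxymethylation, in which oxidative addition and reductive elimination at the alkenyl bromide proceed with retention so that CH2OH takes the place cis to ring A, and no base is present that could eliminate HBr to the diarylalkyne.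

**Step 8**
Reactants: 13 the (Z)-allylic alcohol
Product: 17 3-[2,4-bis(methoxymethoxy)phenyl]-5,7-dimethoxy-6-(3-methylbut-2-en-1-yl)-2H-chromene, via dilithiated chloroarene 14 (not isolated), via aryne alkoxide 15 (not isolated), via 8-lithiochromene 16 (not isolated)
Conditions: LiTMP (TMPH, n-BuLi; 4 equiv), THF (dilute), −78 → 0 °C; aq NH4Cl
Reagents that add atoms: none
Why: One equivalent of LiTMP gives the lithium alkoxide, a further one removes the only proton of ring A (C8a–H, acidified by the ortho chlorine and reached through the alkoxide–amide aggregate) to give 14, and loss of LiCl on warming gives the C8≡C8a aryne 15. The alkoxide oxygen then adds to C8a in the ring plane (6-exo-dig, since C8 lies outside the new ring), and aryllithium 16, flanked by O1 and C7–OMe, takes its proton from TMPH or the quench. The closest known reaction types are the cine-substitution of 2-haloanisoles through 3-methoxybenzyne and the closure of chromans by addition of a tethered alkoxide to an aryne. Site selectivity is secured twice: only one aryne can form because C7 bears methoxy and not hydrogen, and both the inductive pull of that methoxy group (charge builds up on C8 next to it) and the tether send oxygen to C8a. The (Z) geometry from steps 6 and 7 holds CH2OLi beside C8a so that closure should outrun addition of the hindered amide, and ring B, trans to ring A, cannot reach the aryne. No stereocentre forms, the prenyl CH2 is shielded by two ortho methoxy groups that hold its C–H bonds near the ring plane, and the excess base covers reversible metalation between the MOM ethers of ring B, which the quench undoes.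

**Step 9**
Reactants: 17 the bis-MOM chromene
Product: 19 dehydroglyasperin D, 4-[5,7-dimethoxy-6-(3-methylbut-2-en-1-yl)-2H-chromen-3-yl]benzene-1,3-diol, via bis(trimethylsilyl) ether 18 (not isolated)
Conditions: TMSOTf, 2,2'-bipyridyl, MeCN, 0 °C → rt; then H2O
Reagents that add atoms: none
Why: Silyl triflate/bipyridyl cleavage of aromatic MOM ethers turns each ArOCH2OMe into ArOSiMe3 (18), which water hydrolyses, so no Brønsted acid is present that could protonate C3=C4 (closure of the 2'-hydroxyl group onto C4 to a pterocarpan) or add to the prenyl group.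

**Compound list**
1 | 1-chloro-2,4-dimethoxybenzene | Clc1ccc(OC)cc1OC | starting material
2 | prenyl bromide | CC(C)=CCBr | starting material
3 | (3-chloro-2,6-dimethoxyphenyl)lithium (not isolated) | [Li]c1c(OC)ccc(Cl)c1OC | intermediate
4 | 1-chloro-2,4-dimethoxy-3-(3-methylbut-2-en-1-yl)benzene | COc1ccc(Cl)c(OC)c1CC=C(C)C | intermediate
5 | aryl(dimethyl)iminium dichlorophosphate (not isolated) | C[N+](C)=Cc1cc(Cl)c(OC)c(CC=C(C)C)c1OC.[O-]P(=O)(Cl)Cl | intermediate
6 | 5-chloro-2,4-dimethoxy-3-(3-methylbut-2-en-1-yl)benzaldehyde | O=Cc1cc(Cl)c(OC)c(CC=C(C)C)c1OC | intermediate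
7 | 1-chloro-5-(2,2-dibromoethenyl)-2,4-dimethoxy-3-(3-methylbut-2-en-1-yl)benzene | BrC(Br)=Cc1cc(Cl)c(OC)c(CC=C(C)C)c1OC | intermediate
8 | 4-bromoresorcinol | Oc1ccc(Br)c(O)c1 | starting material
9 | 1-bromo-2,4-bis(methoxymethoxy)benzene | COCOc1ccc(Br)c(OCOC)c1 | intermediate
10 | [2,4-bis(methoxymethoxy)phenyl]lithium (not isolated) | [Li]c1ccc(OCOC)cc1OCOC | intermediate
11 | [2,4-bis(methoxymethoxy)phenyl]boronic acid | OB(O)c1ccc(OCOC)cc1OCOC | intermediate
12 | (Z)-bromoalkene, Br cis to ring A | Br/C(c1ccc(OCOC)cc1OCOC)=C\c1cc(Cl)c(OC)c(CC=C(C)C)c1OC | intermediate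
13 | (Z)-allylic alcohol, CH2OH cis to ring A | OC/C(c1ccc(OCOC)cc1OCOC)=C\c1cc(Cl)c(OC)c(CC=C(C)C)c1OC | intermediate
14 | lithium alkoxide of 13 lithiated at C8a (not isolated) | [Li]OC/C(c1ccc(OCOC)cc1OCOC)=C\c1c([Li])c(Cl)c(OC)c(CC=C(C)C)c1OC | intermediate
15 | C8≡C8a aryne lithium alkoxide (not isolated) | [Li]OC/C(c1ccc(OCOC)cc1OCOC)=C\C1=C(OC)C(CC=C(C)C)=C(OC)C#C1 | intermediate
16 | 8-lithio derivative of 17 (not isolated) | COc1c([Li])c2c(c(OC)c1CC=C(C)C)C=C(c1ccc(OCOC)cc1OCOC)CO2 | intermediate
17 | 3-[2,4-bis(methoxymethoxy)phenyl]-5,7-dimethoxy-6-(3-methylbut-2-en-1-yl)-2H-chromene | COc1cc2c(c(OC)c1CC=C(C)C)C=C(c1ccc(OCOC)cc1OCOC)CO2 | intermediate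
18 | 2',4'-bis(trimethylsilyl) ether of 19 (not isolated) | COc1cc2c(c(OC)c1CC=C(C)C)C=C(c1ccc(O[Si](C)(C)C)cc1O[Si](C)(C)C)CO2 | intermediate
19 | dehydroglyasperin D | COc1cc2c(c(OC)c1CC=C(C)C)C=C(c1ccc(O)cc1O)CO2 | target

**Step count and risks**
Total step count: 9. Longest linear sequence: 7 (steps 1, 2, 3, 6, 7, 8, 9).

**Step 8.**
- What may go wrong: metalation of the doubly activated prenyl CH2 with migration of its double bond into conjugation, addition of the amide to the aryne, or slow ring metalation.
- The fallback moves the chlorine one position and closes the same ring by palladium catalysis. It sets out from 2 (and later uses 11) and comes back at 17.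
- Purchased 1-chloro-3,5-dimethoxybenzene F1 is lithiated between its methoxy groups (n-BuLi, THF, 0 °C) and alkylated with 2 to the symmetrical 5-chloro-1,3-dimethoxy-2-(3-methylbut-2-en-1-yl)benzene F2.
- Vilsmeier–Haack formylation at either of its two equivalent free positions gives 6-chloro-2,4-dimethoxy-3-(3-methylbut-2-en-1-yl)benzaldehyde F3.
- CBr4/PPh3 gives the dibromoalkene F4. The trans-selective Suzuki–Miyaura coupling with 11 gives the (Z)-bromoalkene F5. Stille hydroxymethylation with Bu3SnCH2OH gives the (Z)-allylic alcohol F6, whose chlorine now sits on C8a.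
- Intramolecular Buchwald–Hartwig etherification (Pd(OAc)2, 2-(di-tert-butylphosphino)-1,1'-binaphthyl, Cs2CO3, toluene, 80 °C) gives 17.

**Step 7.**
- What may go wrong: slow transmetalation at the crowded alkenyl bromide, competing butyl transfer, or protodestannylation of the reagent.
- The fallback sets out from 12 and comes back at 13.
- Palladium-catalysed methoxycarbonylation with retention (PdCl2(PPh3)2, CO, MeOH, Et3N, DMF, 70 °C) gives the methyl (Z)-2,3-diarylacrylate F7.
- DIBAL-H (CH2Cl2, −78 °C) reduces F7 to 13.

**Step 2.**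
- What may go wrong: addition of HCl to the prenyl double bond, or sluggish substitution at the crowded, chlorine-deactivated ring.
- The fallback builds the aldehyde from the phenol level and replaces steps 1 and 2. It sets out from 2 and comes back at 6.
- Purchased 5-chloro-2,4-dihydroxybenzaldehyde F8 is C-prenylated with 2 at C3, its only free nucleophilic ring carbon (KOH, MeOH/H2O, 0 °C → rt, phenoxide C-alkylation), to 5-chloro-2,4-dihydroxy-3-(3-methylbut-2-en-1-yl)benzaldehyde F9.
- Both phenols are then methylated (MeI, K2CO3, DMF) to give 6.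

**Further compounds**
F1 | step 8 | 1-chloro-3,5-dimethoxybenzene (purchased) | COc1cc(Cl)cc(OC)c1
F2 | step 8 | 5-chloro-1,3-dimethoxy-2-(3-methylbut-2-en-1-yl)benzene | COc1cc(Cl)cc(OC)c1CC=C(C)C
F3 | step 8 | 6-chloro-2,4-dimethoxy-3-(3-methylbut-2-en-1-yl)benzaldehyde | O=Cc1c(Cl)cc(OC)c(CC=C(C)C)c1OC
F4 | step 8 | 1-chloro-2-(2,2-dibromoethenyl)-3,5-dimethoxy-4-(3-methylbut-2-en-1-yl)benzene | BrC(Br)=Cc1c(Cl)cc(OC)c(CC=C(C)C)c1OC
F5 | step 8 | (Z)-bromoalkene with chlorine on C8a | Br/C(c1ccc(OCOC)cc1OCOC)=C\c1c(Cl)cc(OC)c(CC=C(C)C)c1OC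
F6 | step 8 | (Z)-allylic alcohol with chlorine on C8a | OC/C(c1ccc(OCOC)cc1OCOC)=C\c1c(Cl)cc(OC)c(CC=C(C)C)c1OC
F7 | step 7 | methyl (Z)-2-[2,4-bis(methoxymethoxy)phenyl]-3-[5-chloro-2,4-dimethoxy-3-(3-methylbut-2-en-1-yl)phenyl]prop-2-enoate | COC(=O)/C(c1ccc(OCOC)cc1OCOC)=C\c1cc(Cl)c(OC)c(CC=C(C)C)c1OC
F8 | step 2 | 5-chloro-2,4-dihydroxybenzaldehyde (purchased) | O=Cc1cc(Cl)c(O)cc1O
F9 | step 2 | 5-chloro-2,4-dihydroxy-3-(3-methylbut-2-en-1-yl)benzaldehyde | O=Cc1cc(Cl)c(O)c(CC=C(C)C)c1O
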